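The vessel is closed, stirred and held at one temperature. Substrate goes to target under a catalyst, and in each run below the target rises and then levels off far short of the substrate charged.

| flask | substrate | catalyst | time |
|---|---|---|---|
| elm | 0.400 M | 0.0400 M |  |
| larch | 0.240 M | 0.0400 M |  |
| ash | 0.400 M | 0.0600 M |  |
| cedar | 1.20 M | 0.0400 M |  |
| alder | 0.200 M | 0.0200 M | 46 min |

| elm run: time / min | elm run: [target] / M | larch run: time / min | larch run: [target] / M | ash run: time / min | ash run: [target] / M | cedar run: time / min | cedar run: [target] / M |
|---|---|---|---|---|---|---|---|
| 1.7 | 0.015 | 1.7 | 0.014 | 1.7 | 0.039 | 1.7 | 0.023 |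
| 5.0 | 0.037 | 5.0 | 0.031 | 5.0 | 0.066 | 5.0 | 0.054 |
| 9.6 | 0.052 | 9.6 | 0.042 | 9.6 | 0.091 | 9.6 | 0.066 |
| 15 | 0.065 | 15 | 0.056 | 15 | 0.099 | 15 | 0.080 |
| 22 | 0.073 | 22 | 0.059 | 22 | 0.109 | 22 | 0.077 |
| 29 | 0.074 | 29 | 0.067 | 29 | 0.110 | 29 | 0.093 |
| 37 | 0.078 | 37 | 0.070 | 37 | 0.118 | 37 | 0.092 |
| 46 | 0.077 | 46 | 0.063 | 46 | 0.106 | 46 | 0.096 |

(each reading ± 0.003 M)

- Overall: substrate -> target, with catalyst as catalyst.
- Constant volume, constant temperature.
- Bound and free are read together.
- An order is taken over about fifteen percent of the charge, up and down.

* order of the initial rate in [substrate], near the charge of the elm run, the rate being that where two percent of its substrate are target (one fixed amount of target, the same in the runs compared)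
* order of the initial rate in [catalyst], near the charge of the elm run, the rate being that where two percent of its substrate are target
* target in the alder run at 46 min, as a share of the substrate charged

I read each run the same way. The plateau P is the mean of the last 3 readings, which is 0.0763 M in the elm run. From the reading at 5.0 min, elm then gives 7.54 min. This is the lifetime τ, the time in which the distance left to the plateau shrinks by a factor e. A flask that has run for time t has passed t/τ lifetimes and has a share e^(−t/τ) of its plateau still to make.

With 0.0667 M as its plateau, the larch run reads 7.99 min. With 0.111 M, the ash run reads 5.56 min.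

Two chemists dispute the alder flask, whose substrate and catalyst are each half of those in elm. The first points to elm and larch, which share a catalyst charge and read much the same τ, and holds a plain first-order view. On that view, scaling every charge alike changes nothing, so alder keeps elm's lifetime and elm's share of the charge, 19.1 %.

The second points to ash, whose lifetime is shorter than elm's at a larger catalyst charge, and argues that catalyst sets the clock and the plateau. The forecast stands on this side: “The catalyst dies or is poisoned after a limited number of turnovers”. It gives 15 % for alder, with orders 0.3 in substrate and 1.9 in catalyst.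

My own reckoning takes τ as inverse in catalyst, so alder has 15.1 min. By 46 min that makes 3.05 lifetimes.

The simulation gives 15.0 % for alder, with orders 0.58 in substrate and 1.8 in catalyst. The first chemist's share loses; the forecast's alder value and catalyst order stand, while its substrate order is too low.

    catalyst + substrate ⇌ catalyst-substrate complex, settled at all times (2.150 M⁻¹)
    catalyst-substrate complex + catalyst → target + 2 catalyst (80.40 M⁻¹ min⁻¹)
    2 substrate → homo dimer (0.9300 M⁻¹ min⁻¹)
    2 catalyst ⇌ resting dimer, settled at all times (26.60 M⁻¹)

Counted on its plateau, the alder run's 3.05 lifetimes leave 4.74 % still to make at 46 min. Its rise ends chiefly through the step from substrate to homo dimer: with that step taken away, the alder run gives 59.6 % instead of 15.0 %. The first chemist's unchanged lifetime has its place between the elm and larch runs. Carried from elm to the larch run, τ counts 2.98 lifetimes at 22.5 min and gives 0.0633 M of target, where the simulation has 0.0600 M.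

The earlier runs and the new flask are calculated with made-up constants, and the scatter is random.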